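The constants here had to be read off the two runs in which Z gave D and E.

| flask | Z | remark | time |
|---|---|---|---|
| Thursday's | 0.10 M | run made earlier |  |
| Sunday's | 0.15 M | run made earlier |  |
| flask | 0.20 M |  | 10 min |

| run | time / min | D / % | E / % |
|---|---|---|---|
| Thursday's | 1.00 | 17.0 | 26.8 |
| Thursday's | 2.00 | 22.9 | 18.2 |
| Thursday's | 3.00 | 26.8 | 10.2 |
| Thursday's | 4.00 | 28.8 | 6.3 |
| Thursday's | 5.00 | 29.1 | 2.8 |
| Thursday's | 6.00 | 30.2 | 1.8 |
| Sunday's | 0.500 | 11.1 | 23.4 |
| Sunday's | 0.833 | 14.9 | 24.5 |
| Sunday's | 1.33 | 18.2 | 22.5 |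
| Sunday's | 2.00 | 22.2 | 17.0 |
| Sunday's | 4.00 | 26.6 | 5.6 |
| Sunday's | 6.00 | 26.9 | 2.3 |

(readings scatter by 0.5 percentage points)

1. ratio of D to E at 1.2 s
2. ratio of D to E at 25 s
3. ratio of D to E at 10 min

- the numbers in the tables scatter with a standard deviation of 0.5 percentage points
- a reading or a percentage of E counts all its forms, free or not

1. On Sunday, D barely moved late on, going from 26.6% to 26.9%, while E fell from 5.6% to 2.3%. So I took the late ratio of D to E to follow the fall in E.

2. At the start of Sunday's run, the natural logarithm of that ratio rose at 0.675 min⁻¹, from 0.500 min to 2.00 min.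

3. From then to 6.00 min it rose at 0.548 min⁻¹, a slowing by a factor of 0.812. I called this late rise per minute of the logarithm of D over E the climb, an apparent first-order rate constant.

4. Thursday's climb read 0.648 min⁻¹, but the scatter on its last E reading moved that by 0.0694 min⁻¹. I carried Sunday's value to the flask.

5. Running Sunday's last ratio on at the climb to 10 min, I reckoned about 105.

6. The forecast gave 0.37 (0.28 to 0.44), 0.46 (0.4 to 0.53) and 85 (45 to 170), warning that “E depends strongly on the tail rate”. My figure stood above its last value, within its range.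

7. The flask gave 0.347, 0.438 and 85.5.

    Z + E ⇌ G, settled at all times (K = 1.40 L mol⁻¹)
    Z ⇌ E (K = 1.80, k = 0.0160 s⁻¹)
    Z ⇌ D (K = 56.0, k = 0.00550 s⁻¹)
    2 Z → J (k = 0.0370 L mol⁻¹ s⁻¹)
    E → Q (k = 0.0120 s⁻¹)

In this flask, Z was down to 23.5% after 1.00 min, with E at 23.6% and D at 15.5%. The turning of E into Q, with a half-life of 0.96 min for free E, was still running in this flask after 5.00 min, with E at 2.99% and Q at 42.2%, and by 10.0 min E stood at 0.308% and Q at 46.1%, while D read 25.7% and then 26.4%. Between those two times this flask's climb was 0.459 min⁻¹, below the 0.548 min⁻¹ I had carried. Averaged from 25 s to 10 min, the rise was 0.550 min⁻¹ in this flask and 0.545 min⁻¹ in the neighbour flask with 0.050 M of Z, which reached 83.2, still inside the forecast's range.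

(All runs stem from a simulated flask for an exercise; the scatter is artificial.)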